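**Plan**

1. Ring C (pyranone) is cut at O1–C2 (cyclodehydration) and at C2–C3 (C-acylation of an α-oxygenated ring-A ketone by the ring-B acid chloride).
2. Ring B loses the prenyl C–C bond (Stille coupling) and, in one cut, both the aryl–O bond and the C3=C4 bond of the dimethylpyran ring. This leads back to a 2-fluorobenzaldehyde and a three-atom C–C–O phosphine oxide. Ring A loses the C8–C(quaternary) bond (aromatic Claisen rearrangement of a 4-O-prenyl ether).
3. Enabling feature: in ring B the ether carbon C4' lies para to C1' (the carboxyl carbon, later C2 of ring C) and ortho to C3'. The carbon on C3' becomes C4 of the pyran ring; as a formyl group it activates fluoride displacement at C4' and then accepts the carbanion that sits three atoms from the new ether oxygen.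
4. Forward order: dimethylpyran ring on the ring-B benzoate, then prenyl, then the acid. Ring A is reverse-prenylated, protected and α-hydroxylated. The pyranone ring is closed last, with loss of all MOM groups.
5. Stereochemistry: the target has no stereocentre. Its only geometric element, the cis ring alkene of the pyran, is fixed by ring closure.

Key step: step 5

Remark: intermediates 9 and 22 are racemic; stannane 11 and the oxaziridine of step 11 are taken as purchased reagents.

**Route**

Step 1
Reactants: 1 methyl 4-fluoro-3-hydroxybenzoate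
Product: 2 methyl 2-bromo-4-fluoro-5-hydroxybenzoate
Conditions: NBS (1.0 equiv), MeCN, 0 °C to rt
Reagents that add atoms: N-bromosuccinimide, O=C1CCC(=O)N1Br
Why: Electrophilic aromatic bromination; the free hydroxyl directs para to itself (C6 of 1), since one ortho position carries fluorine and the other is flanked by the ester, and this places the halogen handle for the later prenyl group.

Step 2
Reactants: 2 methyl 2-bromo-4-fluoro-5-hydroxybenzoate
Product: 3 methyl 2-bromo-4-fluoro-5-(methoxymethoxy)benzoate
Conditions: MOMCl, i-Pr2NEt, CH2Cl2, 0 °C to rt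
Reagents that add atoms: chloromethyl methyl ether, COCCl
Why: O-alkylation of the phenol (Williamson-type acetal formation) gives the base-stable MOM ether needed for the metalation and SNAr steps.

Step 3
Reactants: 3 methyl 2-bromo-4-fluoro-5-(methoxymethoxy)benzoate
Product: 4 methyl 2-bromo-4-fluoro-3-formyl-5-(methoxymethoxy)benzoate
Conditions: LDA (1.1 equiv), THF, -78 °C; DMF, -78 °C; AcOH
Reagents that add atoms: N,N-dimethylformamide, CN(C)C=O
Why: Deprotonative lithiation and Bouveault formylation; the C3–H flanked by fluorine and bromine is the most acidic ring proton, LDA at -78 °C should remove it without attacking the methyl ester, and DMF delivers the formyl group.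

Step 4
Reactants: 5 methyl(diphenyl)phosphine oxide; 6 acetone
Product: 7 (2-hydroxy-2-methylpropyl)diphenylphosphine oxide
Conditions: n-BuLi, THF, -78 °C; then 6, -78 to 0 °C; H2O
Reagents that add atoms: none
Why: Addition of the α-lithio phosphine oxide to the ketone is the first stage of a Horner–Wittig olefination; it stops at the lithium alkoxide, which is stable and gives the β-hydroxy phosphine oxide on protonation.

Step 5
Reactants: 4 methyl 2-bromo-4-fluoro-3-formyl-5-(methoxymethoxy)benzoate; 7 (2-hydroxy-2-methylpropyl)diphenylphosphine oxide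
Product: 10 methyl 5-bromo-8-(methoxymethoxy)-2,2-dimethyl-2H-chromene-6-carboxylate, via aryl ether 8 (not isolated), via cis-oxido phosphine oxide 9 (not isolated)
Conditions: 7 (2.3 equiv), NaH (2.2 equiv), THF–DMF, 0 °C; then 4, -20 °C to rt; then 55 °C
Reagents that add atoms: none
Why: Proposed new method: the sodium alkoxide of 7 adds to C4 of 4 and expels fluoride through a Meisenheimer adduct stabilised by the ortho-formyl and para-ester groups (SNAr, aryl–O bond, gives 8); a second equivalent of alkoxide then deprotonates the CH2 next to phosphorus, the carbanion adds to the neighbouring formyl carbon (C–C bond, gives 9), and syn-elimination of sodium diphenylphosphinate through a four-membered oxaphosphetane leaves the ring alkene. The closest known reaction types are the Horner–Wittig olefination of β-hydroxy phosphine oxides with sodium or potassium bases and the SNAr–aldol condensation cascades of 2-fluorobenzaldehydes with heteroatom-substituted C–H acids that give benzo-fused heterocycles. The pyran ring closes by 6-exo-trig attack of the phosphorus-stabilised carbanion on the aldehyde, the ether oxygen already being in the tether. The two stereocentres of 9 are transient: only the 3,4-cis adduct can eliminate, the trans adduct should return by retro-addition, and the product has no stereocentre, its alkene geometry being fixed by the six-membered ring. The selectivity needed is O-arylation of the tertiary alkoxide before it undergoes its own Horner–Wittig fragmentation to 2-methylpropene; the sodium counter-ion and low temperature (sodium oxido phosphine oxides eliminate on warming) and the doubly activated, non-enolisable fluoroaldehyde should secure it, and the excess of 7 covers any loss.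

Step 6
Reactants: 10 methyl 5-bromo-8-(methoxymethoxy)-2,2-dimethyl-2H-chromene-6-carboxylate; 11 tributyl(3-methylbut-2-en-1-yl)stannane
Product: 12 methyl 8-(methoxymethoxy)-2,2-dimethyl-5-(3-methylbut-2-en-1-yl)-2H-chromene-6-carboxylate
Conditions: Pd2(dba)3 (cat.), P(t-Bu)3 (cat.), CsF, 1,4-dioxane, 90 °C
Reagents that add atoms: none
Why: Stille coupling; after oxidative addition of the hindered aryl bromide and allyl transfer from tin, reductive elimination at the unsubstituted allyl terminus should give the linear prenyl arene, because the branched isomer would need a quaternary carbon between two ortho substituents.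

Step 7
Reactants: 12 methyl 8-(methoxymethoxy)-2,2-dimethyl-5-(3-methylbut-2-en-1-yl)-2H-chromene-6-carboxylate
Product: 13 8-(methoxymethoxy)-2,2-dimethyl-5-(3-methylbut-2-en-1-yl)-2H-chromene-6-carboxylic acid
Conditions: LiOH, THF–MeOH–H2O, 50 °C; then 1 M HCl to pH 4, 0 °C
Reagents that add atoms: lithium hydroxide, [Li+].[OH-]
Why: Saponification (BAc2 ester hydrolysis); the MOM acetal, the chromene and the prenyl group are inert to hydroxide.

Step 8
Reactants: 14 1-(2,4,6-trihydroxyphenyl)ethan-1-one; 15 3-methylbut-2-en-1-ol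
Product: 16 1-{2,6-dihydroxy-4-[(3-methylbut-2-en-1-yl)oxy]phenyl}ethan-1-one
Conditions: PPh3, DIAD, THF, 0 °C to rt
Reagents that add atoms: none
Why: Mitsunobu etherification; the 4-hydroxyl, the most acidic and the only one not hydrogen-bonded to the acetyl group, is alkylated at the primary carbon of the activated alcohol, and the neutral conditions avoid C-prenylation of the phloroglucinol ring.

Step 9
Reactants: 16 1-{2,6-dihydroxy-4-[(3-methylbut-2-en-1-yl)oxy]phenyl}ethan-1-one
Product: 17 1-[2,4,6-trihydroxy-3-(2-methylbut-3-en-2-yl)phenyl]ethan-1-one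
Conditions: PhNEt2, 190 °C
Reagents that add atoms: none
Why: Aromatic Claisen rearrangement ([3,3]-sigmatropic shift) to either of the two equivalent ortho positions and tautomerisation give the 1,1-dimethylallyl group at C3; the para position carries the acetyl group, so the para-Claisen–Cope pathway is closed.

Step 10
Reactants: 17 1-[2,4,6-trihydroxy-3-(2-methylbut-3-en-2-yl)phenyl]ethan-1-one
Product: 18 1-[2-hydroxy-4,6-bis(methoxymethoxy)-3-(2-methylbut-3-en-2-yl)phenyl]ethan-1-one
Conditions: MOMCl (2.1 equiv), i-Pr2NEt, CH2Cl2, 0 °C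
Reagents that add atoms: chloromethyl methyl ether, COCCl
Why: O-alkylation (acetal formation) should take the non-chelated 4-hydroxyl and the less hindered ortho hydroxyl at C6, leaving free the 2-hydroxyl that is hydrogen-bonded to the carbonyl and flanked by the quaternary side chain; this fixes the direction of the later pyranone closure.

Step 11
Reactants: 18 1-[2-hydroxy-4,6-bis(methoxymethoxy)-3-(2-methylbut-3-en-2-yl)phenyl]ethan-1-one
Product: 19 2-hydroxy-1-[2-hydroxy-4,6-bis(methoxymethoxy)-3-(2-methylbut-3-en-2-yl)phenyl]ethan-1-one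
Conditions: KHMDS (2.3 equiv), THF, -78 °C; 3-phenyl-2-(phenylsulfonyl)oxaziridine, -78 °C; AcOH
Reagents that add atoms: 3-phenyl-2-(phenylsulfonyl)oxaziridine, O=S(=O)(c1ccccc1)N1OC1c1ccccc1
Why: Enolate α-hydroxylation with an N-sulfonyloxaziridine (Davis oxidation); the phenoxide–enolate dianion attacks the electrophilic oxaziridine oxygen, and the unactivated vinyl group is not oxidised by this reagent.

Step 12
Reactants: 19 2-hydroxy-1-[2-hydroxy-4,6-bis(methoxymethoxy)-3-(2-methylbut-3-en-2-yl)phenyl]ethan-1-one
Product: 20 1-[2-hydroxy-4,6-bis(methoxymethoxy)-3-(2-methylbut-3-en-2-yl)phenyl]-2-(methoxymethoxy)ethan-1-one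
Conditions: MOMCl (1.1 equiv), i-Pr2NEt, CH2Cl2, 0 °C
Reagents that add atoms: chloromethyl methyl ether, COCCl
Why: O-alkylation of the primary alcohol (acetal formation); the chelated, doubly flanked phenol that survives the same reagent in step 10 should again stay free.

Step 13
Reactants: 13 8-(methoxymethoxy)-2,2-dimethyl-5-(3-methylbut-2-en-1-yl)-2H-chromene-6-carboxylic acid; 20 1-[2-hydroxy-4,6-bis(methoxymethoxy)-3-(2-methylbut-3-en-2-yl)phenyl]-2-(methoxymethoxy)ethan-1-one
Product: 22 1-[2-hydroxy-4,6-bis(methoxymethoxy)-3-(2-methylbut-3-en-2-yl)phenyl]-2-(methoxymethoxy)-3-[8-(methoxymethoxy)-2,2-dimethyl-5-(3-methylbut-2-en-1-yl)-2H-chromen-6-yl]propane-1,3-dione, via acid chloride 21 (not isolated)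
Conditions: 13, 1-chloro-N,N,2-trimethylprop-1-en-1-amine, CH2Cl2, 0 °C to rt; then added to 20, LiHMDS (3.2 equiv), THF, -78 to -20 °C; AcOH
Reagents that add atoms: none
Why: Acyl chloride formation under neutral conditions with the α-chloroenamine, then Claisen-type C-acylation of the lithium phenoxide–enolate dianion of 20 (the one-flask variant of the Baker–Venkataraman route), gives the 2-alkoxy-1,3-diketone; the third equivalent of base removes the acidic proton of the product and drives the acylation.

Step 14
Reactants: 22 1-[2-hydroxy-4,6-bis(methoxymethoxy)-3-(2-methylbut-3-en-2-yl)phenyl]-2-(methoxymethoxy)-3-[8-(methoxymethoxy)-2,2-dimethyl-5-(3-methylbut-2-en-1-yl)-2H-chromen-6-yl]propane-1,3-dione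
Product: 24 Broussoflavonol D, via tetrakis-MOM flavonol 23 (not isolated)
Conditions: 3 M HCl (aq)–MeOH (1:9), 45 °C
Reagents that add atoms: none
Why: Acid-catalysed cyclodehydration (the free 2-hydroxyl adds to the ring-B carbonyl in a 6-exo-trig closure and the hemiketal loses water to the pyranone) followed by methanolysis of the four MOM acetals should give the flavonol; only O2 is free when the ring closes, so the 1,1-dimethylallyl group ends at C8.

**Compound list**

1 | methyl 4-fluoro-3-hydroxybenzoate | COC(=O)c1ccc(F)c(O)c1 | starting material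
2 | methyl 2-bromo-4-fluoro-5-hydroxybenzoate | COC(=O)c1cc(O)c(F)cc1Br | intermediate
3 | methyl 2-bromo-4-fluoro-5-(methoxymethoxy)benzoate | COC(=O)c1cc(OCOC)c(F)cc1Br | intermediate
4 | methyl 2-bromo-4-fluoro-3-formyl-5-(methoxymethoxy)benzoate | COC(=O)c1cc(OCOC)c(F)c(C=O)c1Br | intermediate
5 | methyl(diphenyl)phosphine oxide | CP(=O)(c1ccccc1)c1ccccc1 | starting material
6 | acetone | CC(C)=O | starting material
7 | (2-hydroxy-2-methylpropyl)diphenylphosphine oxide | CC(C)(O)CP(=O)(c1ccccc1)c1ccccc1 | intermediate
8 | methyl 2-bromo-4-{[1-(diphenylphosphoryl)-2-methylpropan-2-yl]oxy}-3-formyl-5-(methoxymethoxy)benzoate (aryl ether, not isolated) | COC(=O)c1cc(OCOC)c(OC(C)(C)CP(=O)(c2ccccc2)c2ccccc2)c(C=O)c1Br | intermediate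
9 | methyl 3,4-cis-5-bromo-3-(diphenylphosphoryl)-4-hydroxy-8-(methoxymethoxy)-2,2-dimethyl-3,4-dihydro-2H-chromene-6-carboxylate (racemic, one enantiomer drawn; present as its sodium alkoxide, not isolated) | COC(=O)c1cc(OCOC)c2OC(C)(C)[C@@H](P(=O)(c3ccccc3)c3ccccc3)[C@@H](O)c2c1Br | intermediate
10 | methyl 5-bromo-8-(methoxymethoxy)-2,2-dimethyl-2H-chromene-6-carboxylate | COC(=O)c1cc(OCOC)c2OC(C)(C)C=Cc2c1Br | intermediate
11 | tributyl(3-methylbut-2-en-1-yl)stannane | CCCC[Sn](CCCC)(CCCC)CC=C(C)C | starting material
12 | methyl 8-(methoxymethoxy)-2,2-dimethyl-5-(3-methylbut-2-en-1-yl)-2H-chromene-6-carboxylate | COC(=O)c1cc(OCOC)c2OC(C)(C)C=Cc2c1CC=C(C)C | intermediate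
13 | 8-(methoxymethoxy)-2,2-dimethyl-5-(3-methylbut-2-en-1-yl)-2H-chromene-6-carboxylic acid | OC(=O)c1cc(OCOC)c2OC(C)(C)C=Cc2c1CC=C(C)C | intermediate
14 | 1-(2,4,6-trihydroxyphenyl)ethan-1-one | CC(=O)c1c(O)cc(O)cc1O | starting material
15 | 3-methylbut-2-en-1-ol | CC(C)=CCO | starting material
16 | 1-{2,6-dihydroxy-4-[(3-methylbut-2-en-1-yl)oxy]phenyl}ethan-1-one | CC(=O)c1c(O)cc(OCC=C(C)C)cc1O | intermediate
17 | 1-[2,4,6-trihydroxy-3-(2-methylbut-3-en-2-yl)phenyl]ethan-1-one | CC(=O)c1c(O)cc(O)c(C(C)(C)C=C)c1O | intermediate
18 | 1-[2-hydroxy-4,6-bis(methoxymethoxy)-3-(2-methylbut-3-en-2-yl)phenyl]ethan-1-one | CC(=O)c1c(OCOC)cc(OCOC)c(C(C)(C)C=C)c1O | intermediate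
19 | 2-hydroxy-1-[2-hydroxy-4,6-bis(methoxymethoxy)-3-(2-methylbut-3-en-2-yl)phenyl]ethan-1-one | OCC(=O)c1c(OCOC)cc(OCOC)c(C(C)(C)C=C)c1O | intermediate
20 | 1-[2-hydroxy-4,6-bis(methoxymethoxy)-3-(2-methylbut-3-en-2-yl)phenyl]-2-(methoxymethoxy)ethan-1-one | COCOCC(=O)c1c(OCOC)cc(OCOC)c(C(C)(C)C=C)c1O | intermediate
21 | 8-(methoxymethoxy)-2,2-dimethyl-5-(3-methylbut-2-en-1-yl)-2H-chromene-6-carbonyl chloride (not isolated) | ClC(=O)c1cc(OCOC)c2OC(C)(C)C=Cc2c1CC=C(C)C | intermediate
22 | 1-[2-hydroxy-4,6-bis(methoxymethoxy)-3-(2-methylbut-3-en-2-yl)phenyl]-2-(methoxymethoxy)-3-[8-(methoxymethoxy)-2,2-dimethyl-5-(3-methylbut-2-en-1-yl)-2H-chromen-6-yl]propane-1,3-dione (racemic at C2, keto tautomer drawn) | COCOC(C(=O)c1c(OCOC)cc(OCOC)c(C(C)(C)C=C)c1O)C(=O)c1cc(OCOC)c2OC(C)(C)C=Cc2c1CC=C(C)C | intermediate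
23 | 3,5,7-tris(methoxymethoxy)-2-[8-(methoxymethoxy)-2,2-dimethyl-5-(3-methylbut-2-en-1-yl)-2H-chromen-6-yl]-8-(2-methylbut-3-en-2-yl)-4H-chromen-4-one (not isolated) | C=CC(C)(C)c1c(OCOC)cc(OCOC)c2c(=O)c(OCOC)c(-c3cc(OCOC)c4c(c3CC=C(C)C)C=CC(C)(C)O4)oc12 | intermediate
24 | Broussoflavonol D, 3,5,7-trihydroxy-2-[8-hydroxy-2,2-dimethyl-5-(3-methylbut-2-en-1-yl)-2H-chromen-6-yl]-8-(2-methylbut-3-en-2-yl)-4H-chromen-4-one | C=CC(C)(C)c1c(O)cc(O)c2c(=O)c(O)c(-c3cc(O)c4c(c3CC=C(C)C)C=CC(C)(C)O4)oc12 | target

**Count and risks**

Total step count: 14. Longest linear sequence: 8 steps (1, 2, 3, 5, 6, 7, 13, 14).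

Steps most likely to fail:

1. Step 5 (Proposed new method). The sodium oxido phosphine oxide of 7 may fragment to 2-methylpropene before it is arylated. Displacement of the fluoride, which sits between the formyl and the MOM-oxy group, may be slow for a tertiary alkoxide. The trans adduct may not revert and so stall the elimination.
Fallback in known chemistry, from 4 back to 10: SNAr of 4 with sodium 2-methylbut-3-en-2-olate (2-methylbut-3-en-2-ol, NaH, DMF, 0 °C) should give the allyl aryl ether methyl 2-bromo-3-formyl-5-(methoxymethoxy)-4-[(2-methylbut-3-en-2-yl)oxy]benzoate F1. Wittig methylenation (Ph3PCH3Br, KOt-Bu, THF) should give the styrene methyl 2-bromo-3-ethenyl-5-(methoxymethoxy)-4-[(2-methylbut-3-en-2-yl)oxy]benzoate F2. Ring-closing olefin metathesis with a second-generation ruthenium benzylidene catalyst (CH2Cl2, 40 °C) should close the pyran ring with loss of ethene and return to 10.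

2. Step 9. At 190 °C a free ortho-hydroxyl may add to the new 1,1-dimethylallyl group (dihydrofuran formation or abnormal Claisen rearrangement), and the prenyl ether may cleave instead of rearranging.
Fallback, from 16 back to 17: acetylation of 16 (Ac2O, pyridine) should give the diacetate 1-{2,6-diacetoxy-4-[(3-methylbut-2-en-1-yl)oxy]phenyl}ethan-1-one F3. Claisen rearrangement of F3 in PhNEt2 with Ac2O and NaOAc present traps the new phenol as it forms and should give the triacetate 1-[2,4,6-triacetoxy-3-(2-methylbut-3-en-2-yl)phenyl]ethan-1-one F4. Methanolysis (K2CO3, MeOH, rt) then returns to 17, so no free phenol is exposed to the high temperature.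

3. Step 14. Under protic acid the freed 7-hydroxyl may add to the neighbouring vinyl group, the prenyl group may take up HCl or methanol, and loss of the MOM group at the second ortho oxygen of ring A before ring closure may let that oxygen cyclise and give the 6-substituted isomer.
Fallback, from 22 back to 24: cyclodehydration of 22 with pyridinium p-toluenesulfonate in toluene at 70 °C with isolation of 23, then cleavage of the four MOM groups by Lewis acid and thiol transacetalisation (ZnBr2, n-PrSH, CH2Cl2, 0 °C), which avoids strong protic acid. This fallback makes no compound outside the list (F0).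

**Further compounds**

F1 | step 5 | methyl 2-bromo-3-formyl-5-(methoxymethoxy)-4-[(2-methylbut-3-en-2-yl)oxy]benzoate | COC(=O)c1cc(OCOC)c(OC(C)(C)C=C)c(C=O)c1Br
F2 | step 5 | methyl 2-bromo-3-ethenyl-5-(methoxymethoxy)-4-[(2-methylbut-3-en-2-yl)oxy]benzoate | COC(=O)c1cc(OCOC)c(OC(C)(C)C=C)c(C=C)c1Br
F3 | step 9 | 1-{2,6-diacetoxy-4-[(3-methylbut-2-en-1-yl)oxy]phenyl}ethan-1-one | CC(=O)Oc1cc(OCC=C(C)C)cc(OC(C)=O)c1C(C)=O
F4 | step 9 | 1-[2,4,6-triacetoxy-3-(2-methylbut-3-en-2-yl)phenyl]ethan-1-one | CC(=O)Oc1cc(OC(C)=O)c(C(C)(C)C=C)c(OC(C)=O)c1C(C)=O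
F0 | step 14 | none | none
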